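## Analysis of the target

The target 24 is a profisetinidin-type biflavanoid, fisetinidol-(4α→8)-fisetinidol: an upper 2-(3,4-dihydroxyphenyl)chromane-3,7-diol (rings A, C and B) is joined through C4 of its pyran ring C to C8 of the resorcinol-type ring D of a second, identical flavan-3-ol (rings D, F and E). There are five stereocentres: C2 (R), C3 (S) and C4 (S) in ring C, and C2 (R) and C3 (S) in ring F. In both pyran rings the C3 hydroxyl is trans to the C2 aryl group, and in ring C it is also trans to ring D at C4, so the two aryl groups on ring C are cis; the two units have the same absolute configuration at C2 and C3. The free polyphenol oxidises easily, and the electron-rich benzylic ether carbons C2 and the doubly benzylic C4 ionise under acid, which would open a pyran ring, epimerise C2 or break the interflavan bond; protecting groups must therefore leave under neutral conditions and the late steps must avoid acid. The first difficulty is the C4–C8 bond: it ends on the ring-D carbon between two oxygens, whereas electrophilic coupling to a resorcinol-type flavan goes to C6, so this bond has to be fixed by the starting material and not by aromatic substitution. The second is the congested core, a diarylmethine carbon surrounded by three ortho oxygen substituents, next to which three contiguous stereocentres must be set. The strategy rests on the trans relationships at C2/C3 of ring F and at C2/C3/C4 of ring C: they are what a syn addition of hydrogen and boron across a C3=C4 double bond, anti to the C2 aryl group, produces, so both pyran rings can be traced back to 2-aryl-2H-chromenes whose C3=C4 bonds are made by ring-closing metathesis. Only the two identical C2 ether centres then have to exist before the rings are closed.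

## Retrosynthetic reasoning

**24 ⇐ 23 (six O–benzyl bonds).** All six phenols are carried as benzyl ethers in hexabenzyl diol 23. Benzyl ethers survive the organolithium, titanium, iridium, ruthenium and borane chemistry of the route and fall in one neutral hydrogenolysis, so the air- and acid-sensitive polyphenol appears only in the last flask. The two C3 alcohols need no protection.

**23 ⇐ 21 (C3–O and C4–H in rings C and F).** Removing the two C3 hydroxyls and the adjacent C4 hydrogens leads to bis-flavene 21. The cut is made here because hydroboration–oxidation is the one reaction that adds H and O syn across an alkene. The forward step has to place boron at C3 of both rings on the face opposite the C2 aryl group (intermediate 22). In ring C the hydrogen delivered to C4 on the same face pushes ring D trans to the new hydroxyl. Three stereocentres thus follow from the two that are present. The ether carbons are S in 19, 20 and 21 (aryl outranks vinyl) and become R in 23 and 24 because C3 gains oxygen; nothing moves in space.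

**21 ⇐ 19 (C3=C4 of both pyran rings; the key disconnection).** Cutting both C3=C4 bonds in the retro-metathesis sense opens rings C and F and gives tetraene 19, through ring-F chromene 20. These are the only ring bonds whose formation needs neither stereocontrol nor acid, and because the two halves of the target are alike, one operation makes both rings. The forward reaction must pair each ether alkene with the right partner: the ring-D ether with its ortho vinyl group (ring F) and the ring-A ether with the 1,1-diarylethene (ring C).

**19 ⇐ 14 + 18 (the two O–C2 bonds).** The aryl–O–C2 bonds are cut to bis-phenol 14 and two molecules of cinnamyl carbonate 18. A catalytic asymmetric allylic etherification gives the branched ethers, and since both centres have the same configuration one catalyst sets both. The step is placed directly before the metathesis so that the ionisable 1-arylallyl ethers meet no other reagent. Carbonate 18 comes from caffeic acid 15 through ester 16 and allylic alcohol 17.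

**14 ⇐ 13 ⇐ 12 (protecting-group change; C=CH2 from C=O).** The two phenols of 14 are masked as allyl ethers in 13, which can be removed without acid in the presence of benzyl ethers, the styrene and the diarylethene. The 1,1-diarylethene is traced to ketone 12. Methylenation is done at this stage, while the ortho substituents of the hindered carbonyl are small and no stereocentre can be harmed.

**12 ⇐ 11 ⇐ 6 + 9 (the bond from the central carbon to C8 of ring D).** This cut gives aryllithium 10, made from bromide 6, and aldehyde 9. C8 lies between two ether oxygens, which is the ideal site for a stabilised aryl anion, and the bromine sits there from the start in 1, so the regiochemistry of the interflavan bond is never in doubt. The carbinol 11 is oxidised to 12.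

**6 ⇐ 5 ⇐ 4 ⇐ 3 ⇐ 1 and 9 ⇐ 8 ⇐ 7.** Formylation of 1 (through iminium salt 2) gives 3, whose two hydroxyls are differentiated by the hydrogen bond to the formyl group: benzyl goes on O4, allyl on O2, and the aldehyde is turned into the vinyl group of 6. The same two etherifications on 7 give 9.

## Alternatives that were turned down

**Alternative 1:** The disconnection is C3–C4 and O1–C2 of ring F, a formal [4+2] across the ring-D phenol oxygen and its benzylic carbon. In the forward key step, dehydration of salicyl alcohol A2 (the finished upper flavan carrying a ring D with a free C8a hydroxyl and a hydroxymethyl group at C4a) in the presence of Z silyl enol ether A1 would give silyl ketal A3 as C2 epimers by an inverse-demand hetero-Diels–Alder reaction; an ionic reduction of the ketal would then set C2.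
- For: ring F arrives with its C3 oxygen at the right oxidation level and already protected, the cycloaddition type is well established, and C2 is never exposed as a chromene.
- Against: A2 already contains the C4–C8 bond and all three ring-C stereocentres, so the hardest bond of the target is not addressed. The new C3 centre would have to be induced across the freely rotating C4–C8 bond by distant stereocentres, for which there is no reliable model. The ketal reduction needs a Lewis acid next to the acid-labile doubly benzylic C4.
- Comparison: it is stronger than the chosen route on the regiochemistry of oxygenation, since no hydroboration is needed. It is linear where the chosen route is bidirectional, and it trades two catalyst-controlled ether centres for one substrate-controlled centre of uncertain sense. In place of that advantage the chosen route makes both heterocycles from 19 in one operation and fixes the C8 attachment by the bromine of 1.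

**Alternative 2:** The disconnection is C3–C4 and O1–C2 of ring C, with C2 at the carboxyl oxidation level. In the forward key step, base would expel the sulfonyl group from sulfone A4 (a ring-A phenol whose benzylic carbon already carries the protected lower flavan); the resulting quinone-methide-type acceptor would take up at C4 the enolate formed from benzyloxyacetyl chloride A5 on a chiral Lewis-base catalyst, and lactonisation on the phenoxide would close ring C as dihydrocoumarin A6.
- For: C3 and C4 come from one catalytic enantioselective annulation under mild base, and C4 is set by the catalyst instead of being relayed from C2.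
- Against: ring B is absent and C2 is a lactone carbonyl in A6, so aryl addition and reduction of the resulting lactol are still needed, each with a stereochemical question at C2 and with an epimerisable alkoxy-bearing C3 next to the carbonyl. The acceptor carbon carries a di-ortho-substituted aryl group, which slows conjugate addition, and catalyst and chiral lower unit may be mismatched. The lower flavan has to be made and functionalised at C8 first.
- Comparison: it is stronger on the control of C4. It is weaker in step economy after the key step (several steps against two) and needs a finished flavan as one partner. The chosen route offers symmetry instead: both halves are treated by the same reactions at the same time.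

**Alternative 3:** The disconnection is C4–C4a of ring F. In the forward key step, acid activation of epoxide A7 (the upper flavan whose ring-D phenol is etherified with a 1-aryl-2,3-epoxypropyl unit) would let the ring-D carbon para to the benzyloxy group attack the terminal epoxide carbon in a Friedel–Crafts alkylation, closing ring F and releasing the C3 hydroxyl in A8.
- For: C2 and C3 of ring F come from an epoxy alcohol whose absolute configuration can be set by reagent control, the hydroxyl emerges where it is needed, and A8 is one hydrogenolysis away from 24.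
- Against: the activating acid meets an electron-rich benzylic ether at C2 and the doubly benzylic C4 of the upper unit, both of which ionise. Attack at the internal epoxide carbon, giving a five-membered ring, competes with the wanted six-membered closure. A7 again presupposes the finished upper unit with its C4–C8 bond.
- Comparison: it is stronger than the chosen route in the reliability of the C3 configuration of ring F and in the number of steps after the key step. It is weaker because its key step runs under acid on the most acid-sensitive intermediate and because it is linear. The chosen route keeps every step after 19 neutral or basic and needs no preformed flavan.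

Key step: step 15

Assumption: the (Sa,Sc,Sc) phosphoramidite is taken to give the S ethers in step 14, following the usual sense of induction of this catalyst family with cinnamyl carbonates and aryloxides; a trial run on a simple phenol would confirm it, and the antipodal ligand would be used if the sense proved opposite.

## Route

Step 1
Reactants: 1 2-bromoresorcinol
Product: 3 3-bromo-2,4-dihydroxybenzaldehyde, via iminium chloride 2 (not isolated)
Conditions: POCl3, DMF, MeCN, −15 °C → rt; then H2O, 50 °C
Reagents that add atoms: N,N-dimethylformamide CN(C)C=O (formyl carbon); water O (carbonyl oxygen)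
Why: Vilsmeier–Haack formylation; C4 and C6 of 1 are equivalent and are each ortho to one hydroxyl and para to the other, so a single aldehyde should result after hydrolysis of iminium salt 2.

Step 2
Reactants: 3 3-bromo-2,4-dihydroxybenzaldehyde
Product: 4 4-(benzyloxy)-3-bromo-2-hydroxybenzaldehyde
Conditions: BnBr (1.05 equiv), NaHCO3, KI (cat.), MeCN, reflux
Reagents that add atoms: benzyl bromide BrCc1ccccc1
Why: Williamson etherification; the 2-hydroxyl is held in a hydrogen bond to the formyl group and the 4-hydroxyl (para to the formyl group, ortho to bromine) is the more acidic, so a weak base should alkylate O4 only.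

Step 3
Reactants: 4 4-(benzyloxy)-3-bromo-2-hydroxybenzaldehyde
Product: 5 2-(allyloxy)-4-(benzyloxy)-3-bromobenzaldehyde
Conditions: allyl bromide, K2CO3, DMF, 50 °C
Reagents that add atoms: allyl bromide C=CCBr
Why: Williamson etherification of the remaining phenol; allyl is used as a temporary group because it survives the organolithium, oxidation and methylenation steps and is later removed by zerovalent palladium without acid.

Step 4
Reactants: 5 2-(allyloxy)-4-(benzyloxy)-3-bromobenzaldehyde
Product: 6 3-(allyloxy)-1-(benzyloxy)-2-bromo-4-ethenylbenzene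
Conditions: Ph3PCH3Br, KOtBu, THF, 0 °C → rt
Reagents that add atoms: methyltriphenylphosphonium bromide C[P+](c1ccccc1)(c1ccccc1)c1ccccc1.[Br-]
Why: Wittig methylenation of an aromatic aldehyde; it installs the vinyl group that becomes C4 of ring F.

Step 5
Reactants: 7 2,4-dihydroxybenzaldehyde
Product: 8 4-(benzyloxy)-2-hydroxybenzaldehyde
Conditions: BnBr (1.05 equiv), NaHCO3, KI (cat.), MeCN, reflux
Reagents that add atoms: benzyl bromide BrCc1ccccc1
Why: Williamson etherification; the chelated 2-hydroxyl stays free and the more acidic 4-hydroxyl is benzylated, as in step 2.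

Step 6
Reactants: 8 4-(benzyloxy)-2-hydroxybenzaldehyde
Product: 9 2-(allyloxy)-4-(benzyloxy)benzaldehyde
Conditions: allyl bromide, K2CO3, DMF, 50 °C
Reagents that add atoms: allyl bromide C=CCBr
Why: Williamson etherification; the phenol must be masked before the aryllithium addition, and allyl matches the group on ring D so that both come off together in step 10.

Step 7
Reactants: 6 3-(allyloxy)-1-(benzyloxy)-2-bromo-4-ethenylbenzene; 9 2-(allyloxy)-4-(benzyloxy)benzaldehyde
Product: 11 [2-(allyloxy)-4-(benzyloxy)phenyl][2-(allyloxy)-6-(benzyloxy)-3-ethenylphenyl]methanol (racemic), via aryllithium 10 (not isolated)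
Conditions: 6, n-BuLi (1.05 equiv), THF, −78 °C, 15 min; then 9, −78 °C; H2O
Reagents that add atoms: none
Why: Bromine–lithium exchange followed by 1,2-addition to an aldehyde; at −78 °C the exchange outruns addition of butyllithium to the styrene, and aryllithium 10 is stabilised by its two flanking ether oxygens. The bond formed here is the future C4–C8 bond; the carbinol centre is racemic and is removed in step 8.

Step 8
Reactants: 11 [2-(allyloxy)-4-(benzyloxy)phenyl][2-(allyloxy)-6-(benzyloxy)-3-ethenylphenyl]methanol
Product: 12 [2-(allyloxy)-4-(benzyloxy)phenyl][2-(allyloxy)-6-(benzyloxy)-3-ethenylphenyl]methanone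
Conditions: activated MnO2 (excess), CH2Cl2, rt
Reagents that add atoms: none
Why: Oxidation of a doubly benzylic alcohol by manganese dioxide; the alkenes and ethers are inert to it.

Step 9
Reactants: 12 [2-(allyloxy)-4-(benzyloxy)phenyl][2-(allyloxy)-6-(benzyloxy)-3-ethenylphenyl]methanone
Product: 13 1-[2-(allyloxy)-4-(benzyloxy)phenyl]-1-[2-(allyloxy)-6-(benzyloxy)-3-ethenylphenyl]ethene
Conditions: Cp2TiMe2 (2.5 equiv), toluene, 70 °C, dark
Reagents that add atoms: dimethyltitanocene [CH3-].[CH3-].[Ti+4].[cH-]1cccc1.[cH-]1cccc1
Why: Petasis methylenation; the titanium methylidene formed on heating is non-basic and compact enough for a diaryl ketone with three ortho substituents, and terminal alkenes only undergo degenerate exchange with it. The step is run before any stereocentre exists.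

Step 10
Reactants: 13 1-[2-(allyloxy)-4-(benzyloxy)phenyl]-1-[2-(allyloxy)-6-(benzyloxy)-3-ethenylphenyl]ethene
Product: 14 1-[4-(benzyloxy)-2-hydroxyphenyl]-1-[6-(benzyloxy)-3-ethenyl-2-hydroxyphenyl]ethene
Conditions: Pd(PPh3)4 (5 mol %), K2CO3, MeOH–THF, rt
Reagents that add atoms: none
Why: Tsuji–Trost-type deallylation; zerovalent palladium ionises the aryl allyl ethers and methanol captures the allyl group, while benzyl ethers, the styrene and the diarylethene are untouched and no acid is used. The bis-phenol is used at once.

Step 11
Reactants: 15 caffeic acid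
Product: 16 benzyl (E)-3-[3,4-bis(benzyloxy)phenyl]prop-2-enoate
Conditions: BnBr (3.3 equiv), K2CO3, DMF, 60 °C
Reagents that add atoms: benzyl bromide BrCc1ccccc1
Why: Exhaustive Williamson alkylation of both phenols and the carboxylate; the E alkene is unaffected.

Step 12
Reactants: 16 benzyl (E)-3-[3,4-bis(benzyloxy)phenyl]prop-2-enoate
Product: 17 (E)-3-[3,4-bis(benzyloxy)phenyl]prop-2-en-1-ol
Conditions: i-Bu2AlH (2.5 equiv), CH2Cl2, −78 → 0 °C; aq. potassium sodium tartrate
Reagents that add atoms: none
Why: 1,2-Reduction of an α,β-unsaturated ester to the allylic alcohol by an aluminium hydride; the alkene geometry is retained.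

Step 13
Reactants: 17 (E)-3-[3,4-bis(benzyloxy)phenyl]prop-2-en-1-ol
Product: 18 (E)-3-[3,4-bis(benzyloxy)phenyl]prop-2-en-1-yl methyl carbonate
Conditions: ClCO2Me, pyridine, CH2Cl2, 0 °C
Reagents that add atoms: methyl chloroformate COC(=O)Cl
Why: Acylation of a primary alcohol; the carbonate is the leaving group for the allylic substitution.

Step 14
Reactants: 14 1-[4-(benzyloxy)-2-hydroxyphenyl]-1-[6-(benzyloxy)-3-ethenyl-2-hydroxyphenyl]ethene; 18 (E)-3-[3,4-bis(benzyloxy)phenyl]prop-2-en-1-yl methyl carbonate (2.6 equiv)
Product: 19 1-[4-(benzyloxy)-2-{[(1S)-1-(3,4-bis(benzyloxy)phenyl)prop-2-en-1-yl]oxy}phenyl]-1-[6-(benzyloxy)-2-{[(1S)-1-(3,4-bis(benzyloxy)phenyl)prop-2-en-1-yl]oxy}-3-ethenylphenyl]ethene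
Conditions: 14, n-BuLi (2.0 equiv), THF, −78 → 0 °C; then 18, [Ir(cod)Cl]2 (4 mol %), O,O'-(S)-(1,1'-binaphthalene-2,2'-diyl) N,N-bis[(S)-1-phenylethyl]phosphoramidite (8 mol %), pre-activated with n-PrNH2, THF, rt → 35 °C
Reagents that add atoms: none
Why: Iridium-catalysed enantioselective allylic etherification of lithium aryloxides with a cinnamyl carbonate; each phenoxide attacks the substituted terminus of the allyl iridium complex to give the branched ether, and the ligand fixes the face, so both new centres should be S irrespective of the substrate. The minor enantiomeric pathway ends in diastereomers, which can be removed at a later stage.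

Step 15
Reactants: 19 tetraene bis[(S)-1-arylallyl] ether
Product: 21 (2S)-7-(benzyloxy)-4-{(2S)-7-(benzyloxy)-2-[3,4-bis(benzyloxy)phenyl]-2H-chromen-8-yl}-2-[3,4-bis(benzyloxy)phenyl]-2H-chromene, via ring-F chromene 20 (not isolated)
Conditions: second-generation Grubbs catalyst (H2IMes)(PCy3)Cl2Ru=CHPh (2 × 5 mol %), 1,4-benzoquinone (20 mol %), degassed toluene (5 mM), 40 °C then 70 °C, Ar sparge, dark
Reagents that add atoms: none
Why: The ruthenium benzylidene exchanges onto a monosubstituted ether alkene (or onto the ring-D vinyl group as an ortho-alkoxybenzylidene chelate), and [2+2] cycloaddition with the alkene held ortho on the same arene followed by cycloreversion releases ethylene. The closest known reaction type is the ring-closing metathesis of aryl allyl ethers bearing an ortho vinyl or ortho 1-arylvinyl group to 2H-chromenes, including enantioenriched 1-arylallyl ethers. Ring F closes first, at 40 °C, as a six-membered ring between the ring-D ether alkene and the ortho vinyl group, giving the disubstituted C3=C4 bond of 20. Ring C then closes at 70 °C, again as a six-membered ring, between the ring-A ether alkene and the 1,1-diarylethene, giving the trisubstituted C3=C4 bond that carries ring D. No stereocentre is formed, and the two S ether centres lie outside the metallacycles and are carried through unchanged. The selectivity needed is the pairing of the alkenes: the ring-D ether could also close a six-membered ring onto the diarylethene, but a monosubstituted styrene reacts far faster than a 1,1-disubstituted alkene next to a di-ortho-substituted arene, and once ring F exists the ring-A ether has no terminal alkene left within reach other than the diarylethene. High dilution disfavours cross-metathesis, benzoquinone suppresses ruthenium hydride migration of the ether double bonds, and darkness with a ceiling of 70 °C guards C2 against electrocyclic opening of the O1–C2 bond.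

Step 16
Reactants: 21 bis-flavene
Product: 23 (2R,3S,4S)-7-(benzyloxy)-4-{(2R,3S)-7-(benzyloxy)-2-[3,4-bis(benzyloxy)phenyl]-3-hydroxy-3,4-dihydro-2H-chromen-8-yl}-2-[3,4-bis(benzyloxy)phenyl]-3,4-dihydro-2H-chromen-3-ol, via bis(alkylborane) 22 (not isolated)
Conditions: BH3·THF (6 equiv), THF, 0 °C → rt; then 3 M NaOH, 30% H2O2, 0 °C → rt
Reagents that add atoms: hydrogen peroxide OO
Why: Hydroboration–oxidation of flav-3-enes; boron adds to C3 in both rings (the benzylic C4 takes the hydrogen and the C2 oxygen also directs boron to C3) on the face opposite the C2 aryl group, which sets C3 (S) in rings C and F. In ring C the hydrogen delivered syn at C4 places ring D trans to the C3 oxygen, which sets C4 (S). Oxidation proceeds with retention, and C2 becomes R by a change of substituent priority only.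

Step 17
Reactants: 23 hexa-O-benzyl diol
Product: 24 (2R,3S,4S)-2-(3,4-dihydroxyphenyl)-4-[(2R,3S)-2-(3,4-dihydroxyphenyl)-3,7-dihydroxy-3,4-dihydro-2H-chromen-8-yl]-3,4-dihydro-2H-chromene-3,7-diol
Conditions: H2 (1 atm), Pd(OH)2/C, THF–MeOH (1:1), rt; filtration and evaporation under N2
Reagents that add atoms: none
Why: Hydrogenolysis of six aryl benzyl ethers under neutral conditions; the secondary alcohols, the ring ethers and the C4–C8 bond are not cleaved at atmospheric pressure without acid, and no stereocentre is touched.

## Compound list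

1 | 2-bromoresorcinol (2-bromobenzene-1,3-diol) | Oc1cccc(O)c1Br | starting material
2 | (3-bromo-2,4-dihydroxybenzylidene)dimethyliminium chloride | C[N+](C)=Cc1ccc(O)c(Br)c1O.[Cl-] | intermediate, not isolated
3 | 3-bromo-2,4-dihydroxybenzaldehyde | O=Cc1ccc(O)c(Br)c1O | intermediate
4 | 4-(benzyloxy)-3-bromo-2-hydroxybenzaldehyde | O=Cc1ccc(OCc2ccccc2)c(Br)c1O | intermediate
5 | 2-(allyloxy)-4-(benzyloxy)-3-bromobenzaldehyde | O=Cc1ccc(OCc2ccccc2)c(Br)c1OCC=C | intermediate
6 | 3-(allyloxy)-1-(benzyloxy)-2-bromo-4-ethenylbenzene | C=Cc1ccc(OCc2ccccc2)c(Br)c1OCC=C | intermediate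
7 | 2,4-dihydroxybenzaldehyde | O=Cc1ccc(O)cc1O | starting material
8 | 4-(benzyloxy)-2-hydroxybenzaldehyde | O=Cc1ccc(OCc2ccccc2)cc1O | intermediate
9 | 2-(allyloxy)-4-(benzyloxy)benzaldehyde | O=Cc1ccc(OCc2ccccc2)cc1OCC=C | intermediate
10 | [2-(allyloxy)-6-(benzyloxy)-3-ethenylphenyl]lithium | [Li]c1c(OCc2ccccc2)ccc(C=C)c1OCC=C | intermediate, not isolated
11 | [2-(allyloxy)-4-(benzyloxy)phenyl][2-(allyloxy)-6-(benzyloxy)-3-ethenylphenyl]methanol, racemic | OC(c1ccc(OCc2ccccc2)cc1OCC=C)c1c(OCc2ccccc2)ccc(C=C)c1OCC=C | intermediate
12 | [2-(allyloxy)-4-(benzyloxy)phenyl][2-(allyloxy)-6-(benzyloxy)-3-ethenylphenyl]methanone | O=C(c1ccc(OCc2ccccc2)cc1OCC=C)c1c(OCc2ccccc2)ccc(C=C)c1OCC=C | intermediate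
13 | 1-[2-(allyloxy)-4-(benzyloxy)phenyl]-1-[2-(allyloxy)-6-(benzyloxy)-3-ethenylphenyl]ethene | C=C(c1ccc(OCc2ccccc2)cc1OCC=C)c1c(OCc2ccccc2)ccc(C=C)c1OCC=C | intermediate
14 | 1-[4-(benzyloxy)-2-hydroxyphenyl]-1-[6-(benzyloxy)-3-ethenyl-2-hydroxyphenyl]ethene | C=C(c1ccc(OCc2ccccc2)cc1O)c1c(OCc2ccccc2)ccc(C=C)c1O | intermediate
15 | caffeic acid | OC(=O)/C=C/c1ccc(O)c(O)c1 | starting material
16 | benzyl (E)-3-[3,4-bis(benzyloxy)phenyl]prop-2-enoate | O=C(OCc1ccccc1)/C=C/c1ccc(OCc2ccccc2)c(OCc2ccccc2)c1 | intermediate
17 | (E)-3-[3,4-bis(benzyloxy)phenyl]prop-2-en-1-ol | OC/C=C/c1ccc(OCc2ccccc2)c(OCc2ccccc2)c1 | intermediate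
18 | (E)-3-[3,4-bis(benzyloxy)phenyl]prop-2-en-1-yl methyl carbonate | COC(=O)OC/C=C/c1ccc(OCc2ccccc2)c(OCc2ccccc2)c1 | intermediate
19 | tetraene: 1-[4-(benzyloxy)-2-{[(1S)-1-(3,4-bis(benzyloxy)phenyl)prop-2-en-1-yl]oxy}phenyl]-1-[6-(benzyloxy)-2-{[(1S)-1-(3,4-bis(benzyloxy)phenyl)prop-2-en-1-yl]oxy}-3-ethenylphenyl]ethene | C(c3ccccc3)Oc1ccc(C(=C)c2c(OCc3ccccc3)ccc(C=C)c2O[C@H](c2ccc(OCc3ccccc3)c(OCc3ccccc3)c2)C=C)c(c1)O[C@H](c1ccc(OCc3ccccc3)c(OCc3ccccc3)c1)C=C | intermediate
20 | ring-F chromene: (2S)-7-(benzyloxy)-8-{1-[4-(benzyloxy)-2-{[(1S)-1-(3,4-bis(benzyloxy)phenyl)prop-2-en-1-yl]oxy}phenyl]ethenyl}-2-[3,4-bis(benzyloxy)phenyl]-2H-chromene | C=C(c1ccc(OCc2ccccc2)cc1O[C@H](c1ccc(OCc2ccccc2)c(OCc2ccccc2)c1)C=C)c1c(OCc2ccccc2)ccc2c1O[C@H](c1ccc(OCc3ccccc3)c(OCc3ccccc3)c1)C=C2 | intermediate, not isolated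
21 | bis-flavene: (2S)-7-(benzyloxy)-4-{(2S)-7-(benzyloxy)-2-[3,4-bis(benzyloxy)phenyl]-2H-chromen-8-yl}-2-[3,4-bis(benzyloxy)phenyl]-2H-chromene | C(c3ccccc3)Oc1ccc2c(c1)O[C@H](c1ccc(OCc3ccccc3)c(OCc3ccccc3)c1)C=C2c1c(OCc3ccccc3)ccc2c1O[C@H](c1ccc(OCc3ccccc3)c(OCc3ccccc3)c1)C=C2 | intermediate
22 | bis(alkylborane): the 3-boryl analogue of 23 in both rings, boron trans to each C2 aryl group, drawn as the BH2 species | C(c3ccccc3)Oc1ccc2c(c1)O[C@H](c1ccc(OCc3ccccc3)c(OCc3ccccc3)c1)[C@@H](B)[C@@H]2c1c(OCc3ccccc3)ccc2c1O[C@H](c1ccc(OCc3ccccc3)c(OCc3ccccc3)c1)[C@@H](B)C2 | intermediate, not isolated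
23 | hexa-O-benzyl diol: (2R,3S,4S)-7-(benzyloxy)-4-{(2R,3S)-7-(benzyloxy)-2-[3,4-bis(benzyloxy)phenyl]-3-hydroxy-3,4-dihydro-2H-chromen-8-yl}-2-[3,4-bis(benzyloxy)phenyl]-3,4-dihydro-2H-chromen-3-ol | C(c3ccccc3)Oc1ccc2c(c1)O[C@H](c1ccc(OCc3ccccc3)c(OCc3ccccc3)c1)[C@@H](O)[C@@H]2c1c(OCc3ccccc3)ccc2c1O[C@H](c1ccc(OCc3ccccc3)c(OCc3ccccc3)c1)[C@@H](O)C2 | intermediate
24 | (2R,3S,4S)-2-(3,4-dihydroxyphenyl)-4-[(2R,3S)-2-(3,4-dihydroxyphenyl)-3,7-dihydroxy-3,4-dihydro-2H-chromen-8-yl]-3,4-dihydro-2H-chromene-3,7-diol | Oc1ccc2c(c1)O[C@H](c1ccc(O)c(O)c1)[C@@H](O)[C@@H]2c1c(O)ccc2c1O[C@H](c1ccc(O)c(O)c1)[C@@H](O)C2 | target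

## Step count and least certain steps

Total: 17 steps. Longest linear sequence: 12 steps (1, 2, 3, 4, 7, 8, 9, 10, 14, 15, 16, 17).

**Step 15 (key step).** The most likely failure is a stalled closure of ring C: the 1,1-diarylethene carries a di-ortho-substituted arene that shields the alkene, so the catalyst may decompose before the second metallacycle forms. The long heating that a slow closure needs would also favour ruthenium hydride migration of the remaining ether double bond and loss of configuration at C2 by reversible ring opening. The fallback closes each ring on an unhindered diene and forms the C4–C8 bond afterwards; it sets out from 4, 8 and 18 and returns at 21.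
- Ring D/F half: aldehyde 4 is methylenated directly with excess Ph3P=CH2 to 3-(benzyloxy)-2-bromo-6-ethenylphenol F1. Its lithium phenoxide is etherified with 18 under the iridium conditions of step 14 to 1-(benzyloxy)-3-{[(1S)-1-(3,4-bis(benzyloxy)phenyl)prop-2-en-1-yl]oxy}-2-bromo-4-ethenylbenzene F2. Second-generation Grubbs catalyst at 40 °C closes ring F to (2S)-7-(benzyloxy)-2-[3,4-bis(benzyloxy)phenyl]-8-bromo-2H-chromene F3.
- Ring A/C half: the lithium phenoxide of 8 is etherified with 18 in the same way to 4-(benzyloxy)-2-{[(1S)-1-(3,4-bis(benzyloxy)phenyl)prop-2-en-1-yl]oxy}benzaldehyde F4. The Ohira–Bestmann reagent (K2CO3, MeOH) gives the 1-ethynyl arene F5. Copper-catalysed Markovnikov protoboration (B2pin2, (SIMes)CuCl, NaOtBu, MeOH) gives the 1-(pinacolboryl)vinyl arene F6. Ring-closing metathesis gives (2S)-7-(benzyloxy)-2-[3,4-bis(benzyloxy)phenyl]-4-(pinacolboryl)-2H-chromene F7.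
- Union: Suzuki–Miyaura coupling of F7 with F3 (Pd(OAc)2, SPhos, K3PO4, toluene–water, 60 °C) gives 21.

**Step 14.** The most likely failure is incomplete etherification at the ring-D phenoxide, which is flanked by a vinyl and a 1-arylvinyl group. Slow attack gives the iridium catalyst time to re-ionise the electron-rich ether already formed on ring A, with loss of branched selectivity and enantiomeric purity, and the double reaction multiplies any leakage into diastereomers. The fallback etherifies each ring before the two are joined, when each phenoxide is less encumbered; it sets out from 4 and 8 and returns at 19. Bromide F2 and aldehyde F4, made as described under step 15, are united as in step 7: bromine–lithium exchange on F2 with n-BuLi at −78 °C and immediate addition of F4 give the bis-ether carbinol F8. MnO2 gives the bis-ether ketone F9, and Cp2TiMe2 in toluene at 70 °C gives 19. The aryllithium must be kept cold and short-lived because the ether C–H next to it is acidic.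

**Step 16.** The most likely failure is slow and unselective addition of borane to the trisubstituted alkene of ring C, whose two faces are both partly covered by the ortho substituents of the perpendicular ring D. Forcing the reaction risks elimination of the β-aryloxy borane with opening of a pyran ring.

**Step 9.** The most likely failure is slow methylenation of the ketone, whose carbonyl is twisted out of conjugation and flanked by three ortho alkoxy groups; long heating with excess titanium reagent could then begin to engage the allyl ether alkenes. The fallback replaces the olefination by addition and elimination; it sets out from 12 and returns at 13. MeLi with anhydrous CeCl3 in THF at −78 °C adds to the carbonyl to give the tertiary alcohol 1-[2-(allyloxy)-4-(benzyloxy)phenyl]-1-[2-(allyloxy)-6-(benzyloxy)-3-ethenylphenyl]ethanol F10. The Burgess reagent in THF at 50 °C dehydrates it toward the only β-hydrogens, those of the methyl group, and gives 13.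

## Further compounds

F1 | step 15 | 3-(benzyloxy)-2-bromo-6-ethenylphenol | C=Cc1ccc(OCc2ccccc2)c(Br)c1O
F2 | step 15 | 1-(benzyloxy)-3-{[(1S)-1-(3,4-bis(benzyloxy)phenyl)prop-2-en-1-yl]oxy}-2-bromo-4-ethenylbenzene | C=Cc1ccc(OCc2ccccc2)c(Br)c1O[C@H](c1ccc(OCc2ccccc2)c(OCc2ccccc2)c1)C=C
F3 | step 15 | (2S)-7-(benzyloxy)-2-[3,4-bis(benzyloxy)phenyl]-8-bromo-2H-chromene | Brc1c(OCc2ccccc2)ccc2c1O[C@H](c1ccc(OCc3ccccc3)c(OCc3ccccc3)c1)C=C2
F4 | step 15 | 4-(benzyloxy)-2-{[(1S)-1-(3,4-bis(benzyloxy)phenyl)prop-2-en-1-yl]oxy}benzaldehyde | O=Cc1ccc(OCc2ccccc2)cc1O[C@H](c1ccc(OCc2ccccc2)c(OCc2ccccc2)c1)C=C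
F5 | step 15 | 4-(benzyloxy)-2-{[(1S)-1-(3,4-bis(benzyloxy)phenyl)prop-2-en-1-yl]oxy}-1-ethynylbenzene | C#Cc1ccc(OCc2ccccc2)cc1O[C@H](c1ccc(OCc2ccccc2)c(OCc2ccccc2)c1)C=C
F6 | step 15 | 2-{1-[4-(benzyloxy)-2-{[(1S)-1-(3,4-bis(benzyloxy)phenyl)prop-2-en-1-yl]oxy}phenyl]ethenyl}-4,4,5,5-tetramethyl-1,3,2-dioxaborolane | C=C(B1OC(C)(C)C(C)(C)O1)c1ccc(OCc2ccccc2)cc1O[C@H](c1ccc(OCc2ccccc2)c(OCc2ccccc2)c1)C=C
F7 | step 15 | (2S)-7-(benzyloxy)-2-[3,4-bis(benzyloxy)phenyl]-4-(4,4,5,5-tetramethyl-1,3,2-dioxaborolan-2-yl)-2H-chromene | C(c3ccccc3)Oc1ccc2c(c1)O[C@H](c1ccc(OCc3ccccc3)c(OCc3ccccc3)c1)C=C2B1OC(C)(C)C(C)(C)O1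
F8 | step 14 | [4-(benzyloxy)-2-{[(1S)-1-(3,4-bis(benzyloxy)phenyl)prop-2-en-1-yl]oxy}phenyl][6-(benzyloxy)-2-{[(1S)-1-(3,4-bis(benzyloxy)phenyl)prop-2-en-1-yl]oxy}-3-ethenylphenyl]methanol, both carbinol epimers | OC(c1ccc(OCc2ccccc2)cc1O[C@H](c1ccc(OCc2ccccc2)c(OCc2ccccc2)c1)C=C)c1c(OCc2ccccc2)ccc(C=C)c1O[C@H](c1ccc(OCc2ccccc2)c(OCc2ccccc2)c1)C=C
F9 | step 14 | [4-(benzyloxy)-2-{[(1S)-1-(3,4-bis(benzyloxy)phenyl)prop-2-en-1-yl]oxy}phenyl][6-(benzyloxy)-2-{[(1S)-1-(3,4-bis(benzyloxy)phenyl)prop-2-en-1-yl]oxy}-3-ethenylphenyl]methanone | O=C(c1ccc(OCc2ccccc2)cc1O[C@H](c1ccc(OCc2ccccc2)c(OCc2ccccc2)c1)C=C)c1c(OCc2ccccc2)ccc(C=C)c1O[C@H](c1ccc(OCc2ccccc2)c(OCc2ccccc2)c1)C=C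
F10 | step 9 | 1-[2-(allyloxy)-4-(benzyloxy)phenyl]-1-[2-(allyloxy)-6-(benzyloxy)-3-ethenylphenyl]ethanol, racemic | CC(O)(c1ccc(OCc2ccccc2)cc1OCC=C)c1c(OCc2ccccc2)ccc(C=C)c1OCC=C
A1 | alternative 1 | (Z)-{[2-(benzyloxy)-1-(3,4-bis(benzyloxy)phenyl)ethenyl]oxy}(tert-butyl)dimethylsilane | CC(C)(C)[Si](C)(C)O/C(=C\OCc1ccccc1)c1ccc(OCc2ccccc2)c(OCc2ccccc2)c1
A2 | alternative 1 | (2R,3S,4S)-3,7-bis(benzyloxy)-2-[3,4-bis(benzyloxy)phenyl]-4-[6-(benzyloxy)-2-hydroxy-3-(hydroxymethyl)phenyl]chromane | C(c3ccccc3)Oc1ccc2c(c1)O[C@H](c1ccc(OCc3ccccc3)c(OCc3ccccc3)c1)[C@@H](OCc3ccccc3)[C@@H]2c1c(OCc3ccccc3)ccc(CO)c1O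
A3 | alternative 1 | ring-F 2-(tert-butyldimethylsilyloxy)-2-aryl-3-benzyloxychroman ketal of the protected dimer, C2 epimers | C(c3ccccc3)Oc1ccc2c(c1)O[C@H](c1ccc(OCc3ccccc3)c(OCc3ccccc3)c1)[C@@H](OCc3ccccc3)[C@@H]2c1c(OCc3ccccc3)ccc2c1OC(O[Si](C)(C)C(C)(C)C)(c1ccc(OCc3ccccc3)c(OCc3ccccc3)c1)[C@@H](OCc3ccccc3)C2
A4 | alternative 2 | 5-(benzyloxy)-2-{[tetra-O-benzylfisetinidol-8-yl](4-tolylsulfonyl)methyl}phenol, either configuration at the sulfonyl carbon | Oc1cc(OCc2ccccc2)ccc1C(S(=O)(=O)c1ccc(C)cc1)c1c(OCc2ccccc2)ccc2c1O[C@H](c1ccc(OCc3ccccc3)c(OCc3ccccc3)c1)[C@@H](OCc3ccccc3)C2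
A5 | alternative 2 | benzyloxyacetyl chloride | O=C(Cl)COCc1ccccc1
A6 | alternative 2 | (3S,4S)-3,7-bis(benzyloxy)-4-(tetra-O-benzylfisetinidol-8-yl)-3,4-dihydrocoumarin | C(c3ccccc3)Oc1ccc2c(c1)OC(=O)[C@@H](OCc3ccccc3)[C@@H]2c1c(OCc3ccccc3)ccc2c1O[C@H](c1ccc(OCc3ccccc3)c(OCc3ccccc3)c1)[C@@H](OCc3ccccc3)C2
A7 | alternative 3 | protected upper flavan whose ring-D phenol is etherified with a 1-[3,4-bis(benzyloxy)phenyl]-2,3-epoxypropyl group | C(c3ccccc3)Oc1ccc2c(c1)O[C@H](c1ccc(OCc3ccccc3)c(OCc3ccccc3)c1)[C@@H](OCc3ccccc3)[C@@H]2c1c(OCc3ccccc3)cccc1O[C@H](c1ccc(OCc3ccccc3)c(OCc3ccccc3)c1)[C@@H]1CO1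
A8 | alternative 3 | hepta-O-benzyl derivative of 24 with the ring-F C3 hydroxyl free | C(c3ccccc3)Oc1ccc2c(c1)O[C@H](c1ccc(OCc3ccccc3)c(OCc3ccccc3)c1)[C@@H](OCc3ccccc3)[C@@H]2c1c(OCc3ccccc3)ccc2c1O[C@H](c1ccc(OCc3ccccc3)c(OCc3ccccc3)c1)[C@@H](O)C2
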